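Z is the reagent to watch in this flask, which Thursday's run has followed so far.

- Thursday's: G 20 mM; Z 0.60 equiv; D 1 equiv; the very flask that is asked about, followed so far
- flask: G 20 mM; Z 0.600 equiv; D 1.00 equiv; time 4.0 h

Thursday's run (percent of the G charged)

| time / min | E / % | G / % |
|---|---|---|
| 3.00 | 13.7 | 76.7 |
| 10.0 | 23.9 | 39.8 |
| 30.0 | 16.4 | 5.9 |
| 120 | 0 | 0 |

(each reading ± 1 percentage point)



* time, not beyond 4.0 h, at which the flask holds most E
* the amount of E, in percent of the G charged, at that time

Take the tallest E reading, 23.9% at 10.0 min, and divide it by the Z charged. That gives one number, 39.8%: the Z load, an occupancy, which is the share of Z sitting in E at that reading if each E holds one Z.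

One number gives you a height but no time, so replace the curve by its mean between readings. Net E gained per G lost is 27.6% between the first two readings and −22.1% between the next two, so the sign turns somewhere between 3.00 min and 30.0 min. My own reckoning puts the top near 10.0 min, at about 23.9%, give or take 1 percentage point.

The forecast says 0.22 h and 26%, later and higher than my reckoning, and warns: “The peak lies between sampled points, so the time is loosely fixed”.

The flask peaks at 0.191 h with 22.7%.

    G → Q (k = 0.00159 /s)
    Z + Q ⇌ E (K = 3070 /M, k = 12.5 /M/s)
    D + Q → J (k = 3.40 /M/s)
    Q → L (k = 0.0103 /s)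
    Q → X (k = 2.58 × 10⁻⁴ /s)

At that top this flask has 62.2% of its Z free and 22.7% E, a Z load of 37.8%, beside the 39.8% taken from the reading. A neighbour flask with 0.360 equiv of Z and D unchanged gets 14.3% from the load and reaches 15.1%. In this flask at 0.121 h, Q goes to J 5.0 times as fast as to L, and the half-lives of Q by those two paths are 0.22 min against 1.1 min. At 4.00 h this flask holds 77.1% J and 22.3% L.

(Readings and results were generated by integration for an exercise, and the scatter is random.)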